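Cuts: after the four O–benzyl bonds and the C4 oxidation level (ketone, 4-ol, C3=C4 alkene), ring C is cut at C3=C4 (metathesis). Further cuts are O1–C2 (allylic etherification), C4a–C4 (formylation, methylenation), C8a–O1 (hydroxylation of an aryl bromide) and C6–CH2 (Grignard addition, ionic reduction).
Enabling feature: C4 sits on C4a of ring A and C3 sits next to the O1-bearing C2, so C3–C4 can be drawn as an alkene between two vinyl groups held ortho by C8a–O1 and C4a. While C4 is an alkene carbon there is no ketone, so the retro-oxa-Michael opening of O1–C2 that would epimerise C2 cannot occur.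
Regiochemistry: C6 lies para to C8a and between the C5 and C7 oxygens, so ring A is built as a symmetric 4-benzyl-3,5-dialkoxyphenol. Its two ortho positions are identical, which excludes the 8-benzyl isomer.
Forward order: rings A, B (2-phenyl) and D (catechol ring of the benzyl group) are bought. D is joined to A, O1 and the C4 carbon are placed on A, the C2–ring B unit is attached through O1, ring C closes last, and hydration, oxidation and hydrogenolysis finish the target.
Stereochemistry: the only stereocentre, C2 (S), comes from ligand control in the iridium-catalysed branched allylic etherification. It is a spectator afterwards, and the transient C4 carbinol epimers converge on oxidation.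

Key step: step 10

Numbering: flavanone locants (O1, C2, C3, C4, C4a, C5 to C8, C8a) are used for the atoms of rings A and C in all intermediates.
Assumption: the (Sa,Sc,Sc) antipode of ligand L, N,N-bis(1-phenylethyl)dinaphtho[2,1-d:1',2'-f][1,3,2]dioxaphosphepin-4-amine, is taken to give the (S)-ether. The sense is to be checked on 14 or 18 against the chiroptical behaviour of (2S)-flavanones, and the equally available mirror-image ligand is used without other change if it is reversed.

Step 1
Reactants: 1 4-bromo-2,6-difluorobenzaldehyde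
Product: 2 2,6-bis(benzyloxy)-4-bromobenzaldehyde
Conditions: BnOH (2.3 equiv), NaH (2.3 equiv), THF, 0 °C to 50 °C
Reagents that add atoms: benzyl alcohol, OCc1ccccc1
Why: Twofold nucleophilic aromatic substitution (addition–elimination): both fluorides stand ortho to the formyl acceptor and fluoride leaves far faster than the para bromide, so the symmetric bis(benzyl ether) should form while the bromide survives as the latent O1.

Step 2
Reactants: 3 3-bromobenzene-1,2-diol
Product: 4 1,2-bis(benzyloxy)-3-bromobenzene
Conditions: BnBr (2.3 equiv), K2CO3, DMF, 60 °C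
Reagents that add atoms: benzyl bromide, BrCc1ccccc1
Why: Williamson ether synthesis of both phenols with a primary benzylic bromide under carbonate base, which leaves the aryl bromide untouched.

Step 3
Reactants: 4 1,2-bis(benzyloxy)-3-bromobenzene; 2 2,6-bis(benzyloxy)-4-bromobenzaldehyde
Product: 6 (RS)-[2,6-bis(benzyloxy)-4-bromophenyl][2,3-bis(benzyloxy)phenyl]methanol, via arylmagnesium bromide 5 (not isolated)
Conditions: Mg, THF, reflux; then 2, THF, 0 °C; aq. NH4Cl
Reagents that add atoms: none
Why: Grignard addition: magnesium inserts into the C–Br bond of 4 without exposing the benzyl ethers to an alkyllithium (so no benzylic metalation or Wittig rearrangement), and 5 adds to the aldehyde of 2 much faster than it can exchange with its aryl bromide; the carbinol centre is racemic and is erased in step 4.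

Step 4
Reactants: 6 (RS)-[2,6-bis(benzyloxy)-4-bromophenyl][2,3-bis(benzyloxy)phenyl]methanol
Product: 7 1,3-bis(benzyloxy)-2-[2,3-bis(benzyloxy)benzyl]-5-bromobenzene
Conditions: Et3SiH (3 equiv), CF3CO2H (5 equiv), CH2Cl2, 0 °C
Reagents that add atoms: none
Why: Ionic hydrogenation: the acid ionises the doubly benzylic alcohol to a diarylmethyl cation stabilised by three ortho alkoxy groups, and the silane traps it by hydride transfer at a temperature at which aryl benzyl ethers and the aryl bromide persist.

Step 5
Reactants: 7 1,3-bis(benzyloxy)-2-[2,3-bis(benzyloxy)benzyl]-5-bromobenzene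
Product: 8 3,5-bis(benzyloxy)-4-[2,3-bis(benzyloxy)benzyl]phenol
Conditions: Pd2(dba)3 (2 mol %), tBuXPhos (8 mol %), KOH (4 equiv), 1,4-dioxane/H2O, 100 °C, argon; then aq. HCl
Reagents that add atoms: potassium hydroxide, [K+].[OH-]
Why: Palladium-catalysed hydroxylation of an aryl halide (C–O cross-coupling): oxidative addition of the unhindered C–Br bond to zerovalent palladium, exchange with hydroxide and reductive elimination promoted by the bulky biaryl phosphine give the phenol, while the ethers and the diarylmethane are inert to aqueous KOH.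

Step 6
Reactants: 8 3,5-bis(benzyloxy)-4-[2,3-bis(benzyloxy)benzyl]phenol
Product: 9 2,4-bis(benzyloxy)-3-[2,3-bis(benzyloxy)benzyl]-6-hydroxybenzaldehyde
Conditions: MgCl2 (1.5 equiv), Et3N (3.75 equiv), (CH2O)n (7 equiv), MeCN, reflux; then aq. HCl
Reagents that add atoms: paraformaldehyde (as formaldehyde), C=O
Why: Casnati–Skattebøl ortho-formylation: the magnesium phenoxide delivers formaldehyde to the ortho carbon within a chelate and a second formaldehyde oxidises the benzylic alkoxide by hydride transfer; para is blocked and the two ortho positions are symmetry-equivalent, so a single isomer should result, with the benzyl group at the future C6.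

Step 7
Reactants: 9 2,4-bis(benzyloxy)-3-[2,3-bis(benzyloxy)benzyl]-6-hydroxybenzaldehyde
Product: 10 3,5-bis(benzyloxy)-4-[2,3-bis(benzyloxy)benzyl]-2-ethenylphenol
Conditions: Ph3PCH3Br (2.5 equiv), KOtBu (2.5 equiv), THF, 0 °C to rt; aq. NH4Cl
Reagents that add atoms: methyltriphenylphosphonium bromide, [Br-].C[P+](c1ccccc1)(c1ccccc1)c1ccccc1
Why: Wittig methylenation with excess non-stabilised ylide: the first equivalent of base only deprotonates the phenol, the phenoxide aldehyde still reacts, and protonation on work-up returns the 2-vinylphenol, which is kept free of acid and used promptly.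

Step 8
Reactants: 11 (E)-cinnamyl alcohol
Product: 12 (E)-cinnamyl methyl carbonate
Conditions: ClCO2Me (1.2 equiv), pyridine, CH2Cl2, 0 °C
Reagents that add atoms: methyl chloroformate, COC(=O)Cl
Why: Acylation of a primary allylic alcohol with a chloroformate (carbonate formation), with pyridine as acid scavenger; the E-alkene is untouched.

Step 9
Reactants: 10 3,5-bis(benzyloxy)-4-[2,3-bis(benzyloxy)benzyl]-2-ethenylphenol; 12 (E)-cinnamyl methyl carbonate
Product: 14 1,3-bis(benzyloxy)-2-[2,3-bis(benzyloxy)benzyl]-4-ethenyl-5-{[(1S)-1-phenylprop-2-en-1-yl]oxy}benzene, via lithium aryloxide 13 (not isolated)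
Conditions: n-BuLi (1.0 equiv), THF, 0 °C; then 12 (1.2 equiv), [Ir(cod)Cl]2 (2 mol %), (Sa,Sc,Sc)-L (4 mol %, pre-activated with n-PrNH2), THF, rt to 50 °C
Reagents that add atoms: none
Why: Iridium-catalysed asymmetric allylic etherification of an aryloxide, a reaction known for 2-vinylphenols: the cyclometallated iridium phosphoramidite ionises 12 to an η3-cinnamyl complex, the aryloxide attacks the phenyl-bearing terminus anti to the metal to give the branched ether, and the ligand antipode decides the allyl face and thereby sets C2 as S.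

Step 10
Reactants: 14 1,3-bis(benzyloxy)-2-[2,3-bis(benzyloxy)benzyl]-4-ethenyl-5-{[(1S)-1-phenylprop-2-en-1-yl]oxy}benzene
Product: 15 (2S)-5,7-bis(benzyloxy)-6-[2,3-bis(benzyloxy)benzyl]-2-phenyl-2H-chromene
Conditions: second-generation Grubbs catalyst RuCl2(=CHPh)(PCy3)(H2IMes) (5 mol %), 1,4-benzoquinone (10 mol %), CH2Cl2 (0.005 M), 40 °C, argon sparge, dark
Reagents that add atoms: none
Why: Olefin metathesis by the Chauvin mechanism: after loss of PCy3 the ruthenium benzylidene exchanges first with the less hindered vinyl group on C2, the new alkylidene adds across the vinyl group on C4a to a ruthenacyclobutane, and cycloreversion releases 15 and a ruthenium methylidene that carries the chain with loss of ethene. The closest known reaction type is the ring-closing metathesis of 2-vinylaryl allyl ethers to 2H-chromenes, including enantioenriched ethers made by iridium-catalysed etherification. Ring C closes as a six-membered ring by intramolecular [2+2] cycloaddition and cycloreversion with both alkene carbons (C3 and C4) ending inside the ring, so the new double bond is necessarily Z. No stereocentre is formed; C2 is a spectator because none of its four bonds takes part and, with C4 an alkene carbon and no carbonyl group present, O1–C2 has no retro-oxa-Michael path for opening. The step needs ring closure to win over intermolecular metathesis and over ruthenium hydride migration of the allyl double bond to an achiral C2=C3 enol ether: the ortho placement of O1 and the C4a vinyl group on rigid ring A, high dilution and removal of ethene secure the first, and 1,4-benzoquinone as hydride scavenger with a mild temperature secures the second. Light and acid are excluded because 2H-chromenes can open photochemically by an oxa-6π electrocyclic reaction to an achiral o-quinone methide and 5,7-dialkoxyflav-3-enes are easily ionised or oxidised to flavylium salts.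

Step 11
Reactants: 15 (2S)-5,7-bis(benzyloxy)-6-[2,3-bis(benzyloxy)benzyl]-2-phenyl-2H-chromene
Product: 17 (2S,4RS)-5,7-bis(benzyloxy)-6-[2,3-bis(benzyloxy)benzyl]-2-phenylchroman-4-ol, via C4 hydroperoxide 16 (not isolated)
Conditions: Co(acac)2 (20 mol %), PhSiH3 (2 equiv), O2 (1 atm), THF, 0 °C to rt, dark; then P(OEt)3 (1.5 equiv), 0 °C
Reagents that add atoms: dioxygen, O=O
Why: Mukaiyama hydration (hydrogen-atom transfer from a cobalt hydride): hydrogen goes to C3 because this gives the C4 benzylic radical conjugated with ring A, O2 traps it and the phosphite reduces hydroperoxide 16 to the alcohol; C2 is not adjacent to the radical and stays S, and the new C4 centre forms without control as an epimer mixture, which is irrelevant because step 12 removes it.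

Step 12
Reactants: 17 (2S,4RS)-5,7-bis(benzyloxy)-6-[2,3-bis(benzyloxy)benzyl]-2-phenylchroman-4-ol
Product: 18 (2S)-5,7-bis(benzyloxy)-6-[2,3-bis(benzyloxy)benzyl]-2-phenyl-2,3-dihydro-4H-chromen-4-one
Conditions: Dess–Martin periodinane (1.3 equiv), pyridine (3 equiv), CH2Cl2, 0 °C
Reagents that add atoms: none
Why: Dess–Martin oxidation: ligand exchange at iodine and internal proton abstraction convert both C4 epimers into one ketone under buffered, weakly basic conditions, so the acid-labile benzylic alcohol does not ionise and no enolate forms that could open O1–C2.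

Step 13
Reactants: 18 (2S)-5,7-bis(benzyloxy)-6-[2,3-bis(benzyloxy)benzyl]-2-phenyl-2,3-dihydro-4H-chromen-4-one
Product: 19 (2S)-6-(2,3-dihydroxybenzyl)-5,7-dihydroxy-2-phenyl-2,3-dihydro-4H-chromen-4-one (CNP0348560.1)
Conditions: H2 (1 atm), 10% Pd/C, EtOAc/MeOH, rt
Reagents that add atoms: none
Why: Catalytic hydrogenolysis of the four primary benzyl aryl ethers under neutral conditions; these cleave faster than the secondary, ring-bound O1–C2 benzylic bond and without enolisation, so the ketone, ring C and the S configuration at C2 should be kept.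

Compound list
1 | 4-bromo-2,6-difluorobenzaldehyde | O=Cc1c(F)cc(Br)cc1F | starting material
2 | 2,6-bis(benzyloxy)-4-bromobenzaldehyde | O=Cc1c(OCc2ccccc2)cc(Br)cc1OCc1ccccc1 | intermediate
3 | 3-bromobenzene-1,2-diol | Oc1cccc(Br)c1O | starting material
4 | 1,2-bis(benzyloxy)-3-bromobenzene | Brc1cccc(OCc2ccccc2)c1OCc1ccccc1 | intermediate
5 | [2,3-bis(benzyloxy)phenyl]magnesium bromide | Br[Mg]c1cccc(OCc2ccccc2)c1OCc1ccccc1 | intermediate
6 | (RS)-[2,6-bis(benzyloxy)-4-bromophenyl][2,3-bis(benzyloxy)phenyl]methanol | OC(c1cccc(OCc2ccccc2)c1OCc1ccccc1)c1c(OCc2ccccc2)cc(Br)cc1OCc1ccccc1 | intermediate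
7 | 1,3-bis(benzyloxy)-2-[2,3-bis(benzyloxy)benzyl]-5-bromobenzene | Brc1cc(OCc2ccccc2)c(Cc2cccc(OCc3ccccc3)c2OCc2ccccc2)c(OCc2ccccc2)c1 | intermediate
8 | 3,5-bis(benzyloxy)-4-[2,3-bis(benzyloxy)benzyl]phenol | Oc1cc(OCc2ccccc2)c(Cc2cccc(OCc3ccccc3)c2OCc2ccccc2)c(OCc2ccccc2)c1 | intermediate
9 | 2,4-bis(benzyloxy)-3-[2,3-bis(benzyloxy)benzyl]-6-hydroxybenzaldehyde | O=Cc1c(O)cc(OCc2ccccc2)c(Cc2cccc(OCc3ccccc3)c2OCc2ccccc2)c1OCc1ccccc1 | intermediate
10 | 3,5-bis(benzyloxy)-4-[2,3-bis(benzyloxy)benzyl]-2-ethenylphenol | C=Cc1c(O)cc(OCc2ccccc2)c(Cc2cccc(OCc3ccccc3)c2OCc2ccccc2)c1OCc1ccccc1 | intermediate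
11 | (E)-cinnamyl alcohol | OC/C=C/c1ccccc1 | starting material
12 | (E)-cinnamyl methyl carbonate | COC(=O)OC/C=C/c1ccccc1 | intermediate
13 | lithium 3,5-bis(benzyloxy)-4-[2,3-bis(benzyloxy)benzyl]-2-ethenylphenoxide | [Li+].[O-]c1cc(OCc2ccccc2)c(Cc2cccc(OCc3ccccc3)c2OCc2ccccc2)c(OCc2ccccc2)c1C=C | intermediate
14 | 1,3-bis(benzyloxy)-2-[2,3-bis(benzyloxy)benzyl]-4-ethenyl-5-{[(1S)-1-phenylprop-2-en-1-yl]oxy}benzene | C=C[C@@H](c1ccccc1)Oc1cc(OCc2ccccc2)c(Cc2cccc(OCc3ccccc3)c2OCc2ccccc2)c(OCc2ccccc2)c1C=C | intermediate
15 | (2S)-5,7-bis(benzyloxy)-6-[2,3-bis(benzyloxy)benzyl]-2-phenyl-2H-chromene | C1=C[C@@H](c2ccccc2)Oc2cc(OCc3ccccc3)c(Cc3cccc(OCc4ccccc4)c3OCc3ccccc3)c(OCc3ccccc3)c21 | intermediate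
16 | (2S,4RS)-5,7-bis(benzyloxy)-6-[2,3-bis(benzyloxy)benzyl]-4-hydroperoxy-2-phenylchromane | OOC1C[C@@H](c2ccccc2)Oc2cc(OCc3ccccc3)c(Cc3cccc(OCc4ccccc4)c3OCc3ccccc3)c(OCc3ccccc3)c21 | intermediate
17 | (2S,4RS)-5,7-bis(benzyloxy)-6-[2,3-bis(benzyloxy)benzyl]-2-phenylchroman-4-ol | OC1C[C@@H](c2ccccc2)Oc2cc(OCc3ccccc3)c(Cc3cccc(OCc4ccccc4)c3OCc3ccccc3)c(OCc3ccccc3)c21 | intermediate
18 | (2S)-5,7-bis(benzyloxy)-6-[2,3-bis(benzyloxy)benzyl]-2-phenyl-2,3-dihydro-4H-chromen-4-one | O=C1C[C@@H](c2ccccc2)Oc2cc(OCc3ccccc3)c(Cc3cccc(OCc4ccccc4)c3OCc3ccccc3)c(OCc3ccccc3)c21 | intermediate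
19 | (2S)-6-(2,3-dihydroxybenzyl)-5,7-dihydroxy-2-phenyl-2,3-dihydro-4H-chromen-4-one | O=C1C[C@@H](c2ccccc2)Oc2cc(O)c(Cc3cccc(O)c3O)c(O)c21 | target

Total steps: 13. Longest linear sequence: 11 steps (1, 3, 4, 5, 6, 7, 9, 10, 11, 12, 13).

Steps most likely to fail

Step 9. Three things may go wrong:
- The very electron-rich, ambident aryloxide may attack through carbon (C8 or the vinyl terminus) instead of oxygen.
- Reversible ionisation of the product ether may erode the branched selectivity and the enantiomeric purity.
- The ortho vinyl group may slow the attack.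

In the fallback the stereocentre is bought and transferred by SN2 displacement.
- Setting out from 10, a Mitsunobu reaction (PPh3, DIAD, toluene, 0 °C) with commercial (R)-3-chloro-1-phenylpropan-1-ol should proceed with inversion to the (S)-3-chloro-1-phenylpropyl aryl ether F1.
- Sodium phenylselenide (PhSeSePh, NaBH4, EtOH) displaces the primary chloride to give the phenyl selenide F2.
- H2O2 in CH2Cl2/pyridine at 0 °C oxidises it to the selenoxide F3.
- The syn elimination of F3 at room temperature can take a hydrogen only from the central CH2 group. The terminal alkene forms without touching C2, and the route is rejoined at 14.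

Step 11. Four things may go wrong:
- The C4 radical may be reduced instead of oxygenated.
- Radical oligomerisation of the electron-rich styrene unit may compete.
- Autoxidation at the doubly benzylic CH2 may occur.
- The acid-labile C4 oxygen function may ionise during isolation.

The fallback replaces the radical process by hydrometalation.
- Setting out from 15, rhodium-catalysed Markovnikov hydroboration is used (catecholborane, [Rh(cod)2]BF4, 1,4-bis(diphenylphosphino)butane, THF, 0 °C). It places boron on the benzylic carbon through an η3-benzyl rhodium intermediate and should give the C4 catechol boronate F4.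
- Oxidation with NaBO3·4H2O in THF/H2O is harmless to C2 because no ketone is present yet, and it rejoins the route at 17.

Step 10. Three things may go wrong:
- The ruthenium methylidene may decay to hydrides, which shift the allyl double bond and erase C2.
- The di-ortho-substituted styrene may engage sluggishly, or the catalyst may rest in a chelated styrenyl ether form.
- The sensitive vinylphenol precursor or the product may be lost through ionisation.

The fallback keeps the C3=C4 closure but redesigns the alkene on C4a.
- Setting out from 9, a Wittig reaction with ethyltriphenylphosphonium bromide and KOtBu gives the more robust 2-(prop-1-enyl)phenol F5.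
- n-BuLi converts it into the lithium aryloxide F6.
- The iridium-catalysed etherification with 12 under the conditions of step 9 gives the (S)-1-phenylallyl 2-(prop-1-enyl)aryl ether F7.
- RuCl2(=CHPh)(PCy3)(H2IMes) then closes ring C with loss of propene. The chain is carried by a longer-lived ruthenium ethylidene instead of the methylidene, and the route is rejoined at 15.

Further compounds
F1 | step 9 | 1,3-bis(benzyloxy)-2-[2,3-bis(benzyloxy)benzyl]-5-{[(1S)-3-chloro-1-phenylpropyl]oxy}-4-ethenylbenzene | ClCC[C@@H](c1ccccc1)Oc1cc(OCc2ccccc2)c(Cc2cccc(OCc3ccccc3)c2OCc2ccccc2)c(OCc2ccccc2)c1C=C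
F2 | step 9 | 1,3-bis(benzyloxy)-2-[2,3-bis(benzyloxy)benzyl]-4-ethenyl-5-{[(1S)-1-phenyl-3-(phenylselanyl)propyl]oxy}benzene | c1ccccc1[Se]CC[C@@H](c1ccccc1)Oc1cc(OCc2ccccc2)c(Cc2cccc(OCc3ccccc3)c2OCc2ccccc2)c(OCc2ccccc2)c1C=C
F3 | step 9 | 1,3-bis(benzyloxy)-2-[2,3-bis(benzyloxy)benzyl]-4-ethenyl-5-{[(1S)-1-phenyl-3-(phenylseleninyl)propyl]oxy}benzene | O=[Se](c1ccccc1)CC[C@@H](c1ccccc1)Oc1cc(OCc2ccccc2)c(Cc2cccc(OCc3ccccc3)c2OCc2ccccc2)c(OCc2ccccc2)c1C=C
F4 | step 11 | 2-{(2S,4RS)-5,7-bis(benzyloxy)-6-[2,3-bis(benzyloxy)benzyl]-2-phenylchroman-4-yl}-1,3,2-benzodioxaborole | C1(B2Oc3ccccc3O2)C[C@@H](c2ccccc2)Oc2cc(OCc3ccccc3)c(Cc3cccc(OCc4ccccc4)c3OCc3ccccc3)c(OCc3ccccc3)c21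
F5 | step 10 | 3,5-bis(benzyloxy)-4-[2,3-bis(benzyloxy)benzyl]-2-(prop-1-en-1-yl)phenol (E/Z mixture) | CC=Cc1c(O)cc(OCc2ccccc2)c(Cc2cccc(OCc3ccccc3)c2OCc2ccccc2)c1OCc1ccccc1
F6 | step 10 | lithium 3,5-bis(benzyloxy)-4-[2,3-bis(benzyloxy)benzyl]-2-(prop-1-en-1-yl)phenoxide | [Li+].[O-]c1cc(OCc2ccccc2)c(Cc2cccc(OCc3ccccc3)c2OCc2ccccc2)c(OCc2ccccc2)c1C=CC
F7 | step 10 | 1,3-bis(benzyloxy)-2-[2,3-bis(benzyloxy)benzyl]-5-{[(1S)-1-phenylprop-2-en-1-yl]oxy}-4-(prop-1-en-1-yl)benzene (E/Z mixture) | C=C[C@@H](c1ccccc1)Oc1cc(OCc2ccccc2)c(Cc2cccc(OCc3ccccc3)c2OCc2ccccc2)c(OCc2ccccc2)c1C=CC
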